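**Retrosynthetic overview**
- The three aryl ester C–O bonds on the central ring are cut last. This leads back to an O-silylated atromentin quinone and three equivalents of one (2Z,4S,5S)-4,5-epoxyhex-2-enoyl donor.
- Two esters come from ordinary O-acylation of the hydroxyquinone. The third comes from a phosphine-gated reductive acylation that aromatises the ring and leaves the fourth oxygen as the free OH.
- The quinone core comes from bromanil: double alkoxide substitution with benzyl alcohol, double Suzuki coupling, then hydrogenolysis.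
- The acyl unit comes from crotonaldehyde: organocatalytic epoxidation sets both stereocentres and a Z-selective olefination sets the alkene.
- Ring order: the oxiranes are formed first, in one batch of acid. All three six-membered rings are bought, and the central ring travels as a quinone and becomes benzenoid only in the key step.

Assumption: the SMILES is taken at face value (each acyl group 2Z,4S,5S). The four oxygens on the central ring of the leuco core are symmetry-equivalent, so the position of the free OH needs no regiocontrol and a neighbouring O-to-O acyl shift is degenerate.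

**Step 1**
Reactants: 1 (E)-crotonaldehyde; 2 methyl bis(2,2,2-trifluoroethyl)phosphonoacetate
Product: 4 methyl (2Z,4S,5S)-4,5-epoxyhex-2-enoate, via (2R,3S)-2,3-epoxybutanal 3 (not isolated)
Conditions: (R)-2-{bis[3,5-bis(trifluoromethyl)phenyl](trimethylsilyloxy)methyl}pyrrolidine (10 mol%), 35% aq H2O2 (1.3 equiv), CH2Cl2, rt, 4 h; phase cut, dry (Na2SO4); solution of 3 added to 2, KN(SiMe3)2, 18-crown-6, THF, −78 °C, 2 h
Reagents that add atoms: hydrogen peroxide, OO
Why: In this iminium–enamine organocatalytic epoxidation the bulky group of the R catalyst blocks the Re face of C3 of the E-iminium ion, so hydroperoxide adds to the Si face and the enamine closes the trans-oxirane to give (2R,3S)-3, whose centres become C4 (S, descriptor changed only by CIP priorities) and C5 (S) of 4, and the Still–Gennari variant of the Horner–Wadsworth–Emmons olefination then gives the Z-alkene under kinetic control.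

**Step 2**
Reactants: 4 methyl (2Z,4S,5S)-4,5-epoxyhex-2-enoate
Product: 5 potassium (2Z,4S,5S)-4,5-epoxyhex-2-enoate
Conditions: KOSiMe3 (1.0 equiv), Et2O, 0 °C → rt, 3 h; filter the precipitate under N2
Reagents that add atoms: potassium trimethylsilanolate, C[Si](C)(C)[O-].[K+]
Why: Anhydrous silanolate cleavage of a methyl ester delivers the carboxylate salt directly, so the lactonisation-prone free Z-epoxy acid is never generated and neither the alkene nor the stereocentres are touched.

**Step 3**
Reactants: 6 bromanil (tetrabromo-1,4-benzoquinone); 7 benzyl alcohol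
Product: 8 2,5-bis(benzyloxy)-3,6-dibromo-1,4-benzoquinone
Conditions: 7 (2.1 equiv), NaH (2.1 equiv), THF, 0 °C; added to 6, THF, −20 → 0 °C, 2 h
Reagents that add atoms: none
Why: This is a double addition–elimination (vinylogous acyl substitution) on a tetrahaloquinone, in which the first alkoxy group deactivates its own vinylogous carbonyl so the second alkoxide enters at the para-related carbon and gives the 2,5-pattern, as with methoxide.

**Step 4**
Reactants: 8 2,5-bis(benzyloxy)-3,6-dibromo-1,4-benzoquinone; 9 4-(tert-butyldimethylsilyloxy)phenylboronic acid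
Product: 10 2,5-bis(benzyloxy)-3,6-bis[4-(tert-butyldimethylsilyloxy)phenyl]-1,4-benzoquinone
Conditions: 9 (2.5 equiv), PdCl2(dppf) (5 mol%), K3PO4 (4 equiv), 1,4-dioxane/H2O 10:1, 70 °C, 6 h, Ar
Reagents that add atoms: none
Why: In this double Suzuki–Miyaura coupling the C–Br bonds are vinylogous acyl bromides that add readily to the zerovalent palladium formed in situ, as established for the 2,5-dimethoxy analogue, and the aryl silyl ethers and benzyl ethers tolerate K3PO4 at 70 °C.

**Step 5**
Reactants: 10 2,5-bis(benzyloxy)-3,6-bis[4-(tert-butyldimethylsilyloxy)phenyl]-1,4-benzoquinone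
Product: 12 2,5-dihydroxy-3,6-bis[4-(tert-butyldimethylsilyloxy)phenyl]-1,4-benzoquinone, via tetrol 11 (not isolated)
Conditions: H2 (1 atm), Pd/C (10 wt%), EtOAc, rt, 3 h; filter; stir the filtrate under air, rt, 1 h
Reagents that add atoms: none
Why: Hydrogenolysis of both benzyl ethers with reduction of the quinone gives the electron-rich tetrol 11, which autoxidises in air to the hydroxyquinone, while aryl TBS ethers are inert to H2 and Pd/C in EtOAc.

**Step 6**
Reactants: 5 potassium (2Z,4S,5S)-4,5-epoxyhex-2-enoate (3.1 equiv); 12 2,5-dihydroxy-3,6-bis[4-(tert-butyldimethylsilyloxy)phenyl]-1,4-benzoquinone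
Product: 17 3,6-bis[4-(tert-butyldimethylsilyloxy)phenyl]-5-hydroxybenzene-1,2,4-triyl tris[(2Z,4S,5S)-4,5-epoxyhex-2-enoate], via acid chloride 13 (not isolated), via bis(acyloxy)quinone 14 (not isolated), via phosphonium phenoxide betaine 15 (not isolated), via aryloxyphosphonium chloride 16 (not isolated)
Conditions: (a) 5, (COCl)2 (3.05 equiv), CH2Cl2, −10 °C, 1 h, cannula-filter; (b) 12, iPr2NEt (2.0 equiv), CH2Cl2, −40 °C, then 13 (2.05 equiv), → 0 °C, 1 h; (c) PPh3 (1.0 equiv), −40 °C, 20 min; (d) 13 (1.0 equiv), −40 → −10 °C, 30 min; (e) pH 7 buffer (Na2HPO4/NaH2PO4), 0 °C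
Reagents that add atoms: oxalyl chloride, ClC(=O)C(=O)Cl (Cl of 13 and 16 only); triphenylphosphine, c1ccc(cc1)P(c1ccccc1)c1ccccc1 (P of 15 and 16 only); none of these atoms remains in 17
Why: Proposed new method: phosphine-gated reductive O-acylation of a quinone, in which 13 first acylates the two vinylogous-acid hydroxyls of 12 in the ordinary way (14), PPh3 then adds to a carbonyl oxygen of the fully substituted, electron-poor quinone (no free ring carbon for C-attack) to give the aromatised 4-(phosphoniooxy)phenoxide 15, the phenoxide of 15 is the only nucleophile left and takes up exactly one more acyl group from 13, and the fourth oxygen stays masked as its P–O+ salt (16) until the buffer releases it as the free OH together with Ph3P=O, so tri- versus tetra-acylation is fixed by mechanism and no stereocentre or Z-alkene is touched at low temperature; the closest known reaction types are Ramirez-type O-adducts of PPh3 with tetrahaloquinones, the Mukaiyama oxidation–reduction condensation with quinone oxidants, and Mitsunobu-type aryl ester formation.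

**Step 7**
Reactants: 17 3,6-bis[4-(tert-butyldimethylsilyloxy)phenyl]-5-hydroxybenzene-1,2,4-triyl tris[(2Z,4S,5S)-4,5-epoxyhex-2-enoate]
Product: 18 5-hydroxy-3,6-bis(4-hydroxyphenyl)benzene-1,2,4-triyl tris[(2Z,4S,5S)-4,5-epoxyhex-2-enoate] (CNP0278429.1)
Conditions: Bu4NF (2.2 equiv), AcOH (2.5 equiv), THF, 0 °C, 30 min, Ar
Reagents that add atoms: none
Why: Fluoride cleaves aryl silyl ethers within minutes, and the AcOH buffer prevents a free phenoxide from forming that could cleave or transfer the aryl esters or open the epoxides, so all six stereocentres and the three Z-alkenes are carried through unchanged.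

**Compound list**
1 | (E)-crotonaldehyde | C/C=C/C=O | starting material
2 | methyl bis(2,2,2-trifluoroethyl)phosphonoacetate | COC(=O)CP(=O)(OCC(F)(F)F)OCC(F)(F)F | starting material
3 | (2R,3S)-2,3-epoxybutanal [(2R,3S)-3-methyloxirane-2-carbaldehyde] | C[C@@H]1O[C@H]1C=O | intermediate
4 | methyl (2Z,4S,5S)-4,5-epoxyhex-2-enoate | C[C@@H]1O[C@H]1/C=C\C(=O)OC | intermediate
5 | potassium (2Z,4S,5S)-4,5-epoxyhex-2-enoate | C[C@@H]1O[C@H]1/C=C\C(=O)[O-].[K+] | intermediate
6 | bromanil (2,3,5,6-tetrabromo-1,4-benzoquinone) | O=C1C(Br)=C(Br)C(=O)C(Br)=C1Br | starting material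
7 | benzyl alcohol | OCc1ccccc1 | starting material
8 | 2,5-bis(benzyloxy)-3,6-dibromo-1,4-benzoquinone | O=C1C(OCc2ccccc2)=C(Br)C(=O)C(OCc2ccccc2)=C1Br | intermediate
9 | 4-(tert-butyldimethylsilyloxy)phenylboronic acid | CC(C)(C)[Si](C)(C)Oc1ccc(cc1)B(O)O | starting material
10 | 2,5-bis(benzyloxy)-3,6-bis[4-(tert-butyldimethylsilyloxy)phenyl]-1,4-benzoquinone | O=C1C(OCc2ccccc2)=C(c2ccc(O[Si](C)(C)C(C)(C)C)cc2)C(=O)C(OCc2ccccc2)=C1c1ccc(O[Si](C)(C)C(C)(C)C)cc1 | intermediate
11 | 3,6-bis[4-(tert-butyldimethylsilyloxy)phenyl]benzene-1,2,4,5-tetrol | Oc1c(O)c(-c2ccc(O[Si](C)(C)C(C)(C)C)cc2)c(O)c(O)c1-c1ccc(O[Si](C)(C)C(C)(C)C)cc1 | intermediate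
12 | 2,5-dihydroxy-3,6-bis[4-(tert-butyldimethylsilyloxy)phenyl]-1,4-benzoquinone | O=C1C(O)=C(c2ccc(O[Si](C)(C)C(C)(C)C)cc2)C(=O)C(O)=C1c1ccc(O[Si](C)(C)C(C)(C)C)cc1 | intermediate
13 | (2Z,4S,5S)-4,5-epoxyhex-2-enoyl chloride | C[C@@H]1O[C@H]1/C=C\C(=O)Cl | intermediate
14 | 2,5-bis[(2Z,4S,5S)-4,5-epoxyhex-2-enoyloxy]-3,6-bis[4-(tert-butyldimethylsilyloxy)phenyl]-1,4-benzoquinone | O=C1C(OC(=O)/C=C\[C@@H]2O[C@H]2C)=C(c2ccc(O[Si](C)(C)C(C)(C)C)cc2)C(=O)C(OC(=O)/C=C\[C@@H]2O[C@H]2C)=C1c1ccc(O[Si](C)(C)C(C)(C)C)cc1 | intermediate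
15 | 2,5-bis(acyloxy)-3,6-diaryl-4-(triphenylphosphoniooxy)phenoxide betaine (acyl = (2Z,4S,5S)-4,5-epoxyhex-2-enoyl, aryl = 4-TBSO-phenyl) | [O-]c1c(OC(=O)/C=C\[C@@H]2O[C@H]2C)c(-c2ccc(O[Si](C)(C)C(C)(C)C)cc2)c(O[P+](c2ccccc2)(c2ccccc2)c2ccccc2)c(OC(=O)/C=C\[C@@H]2O[C@H]2C)c1-c1ccc(O[Si](C)(C)C(C)(C)C)cc1 | intermediate
16 | [2,4,5-tris(acyloxy)-3,6-diarylphenoxy]triphenylphosphonium chloride (same acyl and aryl groups) | [Cl-].C[C@@H]1O[C@H]1/C=C\C(=O)Oc1c(OC(=O)/C=C\[C@@H]2O[C@H]2C)c(-c2ccc(O[Si](C)(C)C(C)(C)C)cc2)c(OC(=O)/C=C\[C@@H]2O[C@H]2C)c(O[P+](c2ccccc2)(c2ccccc2)c2ccccc2)c1-c1ccc(O[Si](C)(C)C(C)(C)C)cc1 | intermediate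
17 | 3,6-bis[4-(tert-butyldimethylsilyloxy)phenyl]-5-hydroxybenzene-1,2,4-triyl tris[(2Z,4S,5S)-4,5-epoxyhex-2-enoate] | C[C@@H]1O[C@H]1/C=C\C(=O)Oc1c(OC(=O)/C=C\[C@@H]2O[C@H]2C)c(-c2ccc(O[Si](C)(C)C(C)(C)C)cc2)c(OC(=O)/C=C\[C@@H]2O[C@H]2C)c(O)c1-c1ccc(O[Si](C)(C)C(C)(C)C)cc1 | intermediate
18 | 5-hydroxy-3,6-bis(4-hydroxyphenyl)benzene-1,2,4-triyl tris[(2Z,4S,5S)-4,5-epoxyhex-2-enoate] (CNP0278429.1) | C[C@@H]1O[C@H]1/C=C\C(=O)Oc1c(OC(=O)/C=C\[C@@H]2O[C@H]2C)c(-c2ccc(O)cc2)c(OC(=O)/C=C\[C@@H]2O[C@H]2C)c(O)c1-c1ccc(O)cc1 | target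

**Step count**
Total step count: 7.
Longest linear sequence: 5 (steps 3, 4, 5, 6, 7 from bromanil). The acid branch runs through steps 1, 2, 6, 7.

**Three steps most likely to fail**

Step 1.
- Risks: aldehyde 3 is small, volatile and water-soluble. Crotonaldehyde is the least hindered substrate for the organocatalyst, so ee and dr may be lower than for larger enals. Three copies of the acid end up in one molecule, so a 97:3 er already produces about 9% of diastereomeric triesters.
- Fallback: it sets out from 1 and comes back at 3, replacing iminium catalysis with a directed metal-catalysed epoxidation. Compound 1 is reduced with NaBH4 and CeCl3·7H2O in MeOH to (E)-but-2-en-1-ol F1. Sharpless asymmetric epoxidation of this alcohol (Ti(OiPr)4, L-(+)-diisopropyl tartrate, tBuOOH, 4 Å sieves, CH2Cl2, −20 °C) gives [(2S,3S)-3-methyloxiran-2-yl]methanol F2. Oxidation of F2 with TEMPO and PhI(OAc)2 in CH2Cl2 gives a solution of 3, which enters the same olefination to reach 4.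

Step 3.
- Risks: benzyl alkoxide is also a hydride and electron donor towards a strongly oxidising tetrahaloquinone, so reduction of 6 and over-substitution can compete with the clean 2,5-disubstitution.
- Fallback: it sets out from 6 and comes back at 8, forming the O–CH2 bond instead of the quinone–O bond. Compound 6 is hydrolysed with aqueous NaOH and acidified to give bromanilic acid F3. O-alkylation of F3 with benzyl bromide and Ag2O in toluene, the classical alkylation of anilic acid silver salts, gives 8.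

Step 6 (the proposed new step).
- Risks: PPh3 could displace an acyloxy group at carbon instead of binding to oxygen. The hindered quinone could react sluggishly. Free phosphine could isomerise Z-enoates. Stray carboxylate could turn the P–O+ group into a fourth ester. Stage (c) can be followed by the colour discharge and by 31P NMR.
- Fallback: it sets out from 12 and comes back at 17, using only known reduce-then-acylate chemistry. Compound 12 is acylated with two equivalents of 13 and iPr2NEt, and 14 is isolated. Shaking 14 with aqueous Na2S2O4 in EtOAc reduces it to 2,5-dihydroxy-3,6-bis[4-(tert-butyldimethylsilyloxy)phenyl]-1,4-phenylene bis[(2Z,4S,5S)-4,5-epoxyhex-2-enoate] F4. One of the two equivalent hydroxyls of F4 is then acylated statistically with 1.0 equiv of 13 and iPr2NEt at −40 °C. Compound 17 is separated by chromatography and recovered F4 is recycled.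

**Further compounds**
F1 | step 1 | (E)-but-2-en-1-ol | C/C=C/CO
F2 | step 1 | [(2S,3S)-3-methyloxiran-2-yl]methanol | C[C@@H]1O[C@H]1CO
F3 | step 3 | bromanilic acid (2,5-dibromo-3,6-dihydroxy-1,4-benzoquinone) | O=C1C(O)=C(Br)C(=O)C(O)=C1Br
F4 | step 6 | 2,5-dihydroxy-3,6-bis[4-(tert-butyldimethylsilyloxy)phenyl]-1,4-phenylene bis[(2Z,4S,5S)-4,5-epoxyhex-2-enoate] | Oc1c(OC(=O)/C=C\[C@@H]2O[C@H]2C)c(-c2ccc(O[Si](C)(C)C(C)(C)C)cc2)c(O)c(OC(=O)/C=C\[C@@H]2O[C@H]2C)c1-c1ccc(O[Si](C)(C)C(C)(C)C)cc1
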